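**Plan**
- Cuts: the acid goes back to aldehyde 29. The bicycle is then opened through C6–C7 (alkenyl–alkenyl bond) together with C7a–C3a and C4–C5 (cycloaddition bonds, indene numbering), giving two open-chain halves, iodotrienal 19 and trienylstannane 27.
- Feature used: the cyclohexene ring (C3a, C4, C5, C6, C7, C7a) has its only double bond C6=C7 opposite the C3a–C4 bond, and C7a and C3a are bridged by C1–C2=C3 with a cis double bond. The bicycle is therefore the adduct of a diene C5=C6–C7=C7a and an E-enal C3a=C4 held three atoms apart, and the C6–C7 σ-bond of that diene can be made by cross-coupling.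
- Forward: 19 (from the Roche ester) and 27 (from 2-ethylacrolein) are joined by Stille coupling. Hexaenal 28 formed in the flask cyclises there, closing the cyclopentene and cyclohexene rings together. The formyl group, kept as the activating group of the dienophile, is oxidised to the acid at the end.
- Stereochemistry: C1 comes from the chiral pool. C3a, C4, C5 and C7a (C4 and C5 quaternary and adjacent) arise in the cycloaddition from the alkene geometries (E from hydrozirconation, Z from Still–Gennari olefination, E from Wittig and bromoenal chemistry), endo addition and allylic 1,3-strain at C1.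

Key step: step 14

Remark on the chemistry: the target is read as the trans-fused (1R,3aR,4R,5S,7aS) isomer; ring locants follow indene numbering (C1 = CH(CH3), C3a and C7a = ring fusion, C4 = carboxyl-bearing carbon).

Step 1
Reactants: 1 methyl (2R)-3-hydroxy-2-methylpropanoate
Product: 2 methyl (2R)-3-{[tert-butyl(dimethyl)silyl]oxy}-2-methylpropanoate
Conditions: tert-butyl(chloro)dimethylsilane, imidazole, CH2Cl2, 0 °C to rt
Reagents that add atoms: tert-butyl(chloro)dimethylsilane CC(C)(C)[Si](C)(C)Cl
Why: Imidazole-mediated silyl ether formation masks the primary alcohol for the organometallic steps and does not touch the stereocentre.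

Step 2
Reactants: 2 methyl (2R)-3-{[tert-butyl(dimethyl)silyl]oxy}-2-methylpropanoate
Product: 4 tert-butyl(dimethyl){[(2S)-2-methylbut-3-yn-1-yl]oxy}silane, via aldehyde 3 (not isolated)
Conditions: iBu2AlH (1.05 equiv), CH2Cl2, −78 °C; then MeOH, K2CO3, dimethyl (1-diazo-2-oxopropyl)phosphonate, −78 °C to rt
Reagents that add atoms: dimethyl (1-diazo-2-oxopropyl)phosphonate CC(=O)C(=[N+]=[N-])P(=O)(OC)OC
Why: Partial ester reduction at −78 °C and release of aldehyde 3 on adding methanol is followed in the same flask by Ohira–Bestmann (Seyferth–Gilbert) homologation to the terminal alkyne, whose mildly basic conditions should leave the α-stereocentre intact.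

Step 3
Reactants: 4 tert-butyl(dimethyl){[(2S)-2-methylbut-3-yn-1-yl]oxy}silane
Product: 6 tert-butyl(dimethyl){[(2S)-2-methylpent-3-yn-1-yl]oxy}silane, via lithium acetylide 5 (not isolated)
Conditions: n-BuLi, THF, −78 °C; then iodomethane, −78 °C to rt
Reagents that add atoms: iodomethane CI
Why: Deprotonation of the terminal alkyne and SN2 methylation of acetylide 5 (acetylide alkylation) install the future C7 methyl group.

Step 4
Reactants: 6 tert-butyl(dimethyl){[(2S)-2-methylpent-3-yn-1-yl]oxy}silane
Product: 8 tert-butyl{[(2S,3E)-4-iodo-2-methylpent-3-en-1-yl]oxy}dimethylsilane, via alkenylzirconocene 7 (not isolated)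
Conditions: Cp2Zr(H)Cl (2.5 equiv), THF, 50 °C; then I2, THF, 0 °C, dark
Reagents that add atoms: iodine II
Why: Syn hydrozirconation of the internal alkyne equilibrates under excess Cp2Zr(H)Cl to regioisomer 7 with zirconium on the methyl-bearing carbon, and iodinolysis with retention gives the E-alkenyl iodide (hydrozirconation–iodination).

Step 5
Reactants: 8 tert-butyl{[(2S,3E)-4-iodo-2-methylpent-3-en-1-yl]oxy}dimethylsilane
Product: 9 (2S,3E)-4-iodo-2-methylpent-3-en-1-ol
Conditions: Bu4NF, THF, 0 °C to rt
Reagents that add atoms: none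
Why: Fluoride-induced desilylation frees the primary alcohol, and the alkenyl iodide is inert to Bu4NF.

Step 6
Reactants: 9 (2S,3E)-4-iodo-2-methylpent-3-en-1-ol
Product: 10 (2S,3E)-4-iodo-2-methylpent-3-enal
Conditions: Dess–Martin periodinane, NaHCO3, CH2Cl2, 0 °C; crude product used at once
Reagents that add atoms: none
Why: Dess–Martin oxidation under bicarbonate buffering gives the β,γ-unsaturated aldehyde without strong acid or base, so that the α-stereocentre should not epimerise before the next step.

Step 7
Reactants: 11 methyl [bis(2,2,2-trifluoroethoxy)phosphoryl]acetate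
Product: 13 methyl 2-[bis(2,2,2-trifluoroethoxy)phosphoryl]butanoate (racemic), via potassium enolate 12 (not isolated)
Conditions: KOtBu, THF, 0 °C; then iodoethane, 0 °C to rt
Reagents that add atoms: iodoethane CCI
Why: C-alkylation of enolate 12 with iodoethane (enolate alkylation) places the future C3 ethyl group on the Still–Gennari reagent.

Step 8
Reactants: 10 (2S,3E)-4-iodo-2-methylpent-3-enal; 13 methyl 2-[bis(2,2,2-trifluoroethoxy)phosphoryl]butanoate
Product: 15 methyl (2Z,4R,5E)-2-ethyl-6-iodo-4-methylhepta-2,5-dienoate, via phosphonate anion 14 (not isolated)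
Conditions: KN(SiMe3)2, 18-crown-6, THF, −78 °C (13 deprotonated first, then 10 added)
Reagents that add atoms: none
Why: In this Still–Gennari variant of the Horner–Wadsworth–Emmons reaction the trifluoroethyl phosphonate anion 14 under dissociating conditions eliminates from the kinetic adduct to give the Z-trisubstituted enoate, placing the ester carbon cis to the stereocentre-bearing chain as the cyclopentene ring later requires.

Step 9
Reactants: 15 methyl (2Z,4R,5E)-2-ethyl-6-iodo-4-methylhepta-2,5-dienoate
Product: 16 (2Z,4R,5E)-2-ethyl-6-iodo-4-methylhepta-2,5-dien-1-ol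
Conditions: iBu2AlH (2.2 equiv), CH2Cl2, −78 °C
Reagents that add atoms: none
Why: 1,2-Reduction of the enoate by the aluminium hydride at −78 °C gives the allylic alcohol with retention of the Z geometry and leaves the alkenyl iodide untouched.

Step 10
Reactants: 16 (2Z,4R,5E)-2-ethyl-6-iodo-4-methylhepta-2,5-dien-1-ol; 17 2-(triphenylphosphoranylidene)propanal
Product: 19 (2E,4Z,6R,7E)-4-ethyl-8-iodo-2,6-dimethylnona-2,4,7-trienal, via Z-enal 18 (not isolated)
Conditions: MnO2, CH2Cl2, rt; then 17, 40 °C, same flask
Reagents that add atoms: none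
Why: Allylic oxidation with MnO2 gives Z-enal 18, which is trapped in the same flask by stabilised ylide 17 in an E-selective Wittig reaction to give the (2E,4Z)-dienal carrying the dienophile.

Step 11
Reactants: 20 2-ethylprop-2-enal
Product: 22 (2E)-3-bromo-2-ethylprop-2-enal, via dibromide 21 (not isolated)
Conditions: Br2, CH2Cl2, −78 to 0 °C; then Et3N, 0 °C to rt
Reagents that add atoms: bromine BrBr
Why: Bromination of the enal followed by amine-induced dehydrobromination through the more acidic CH2Br hydrogen should give the β-bromoenal with bromine trans to the formyl group, by analogy with the 2-methyl series.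

Step 12
Reactants: 22 (2E)-3-bromo-2-ethylprop-2-enal; 23 diethyl [(2E)-3-phenylprop-2-en-1-yl]phosphonate
Product: 25 [(1E,3E,5E)-6-bromo-5-ethylhexa-1,3,5-trien-1-yl]benzene, via lithiated phosphonate 24 (not isolated)
Conditions: LiN(SiMe3)2, THF, −78 °C (23 deprotonated first, then 22 added), −78 to 0 °C
Reagents that add atoms: none
Why: Horner–Wadsworth–Emmons reaction of the allylic phosphonate anion 24 with the aldehyde forms the central E double bond and leaves the bromoalkene geometry unchanged.

Step 13
Reactants: 25 [(1E,3E,5E)-6-bromo-5-ethylhexa-1,3,5-trien-1-yl]benzene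
Product: 27 tributyl[(1E,3E,5E)-2-ethyl-6-phenylhexa-1,3,5-trien-1-yl]stannane, via alkenyllithium 26 (not isolated)
Conditions: t-BuLi (2 equiv), Et2O, −78 °C; then Bu3SnCl, −78 °C to rt
Reagents that add atoms: tributyltin chloride CCCC[Sn](Cl)(CCCC)CCCC
Why: Bromine–lithium exchange gives alkenyllithium 26, configurationally stable at −78 °C, which is stannylated with retention (halogen–metal exchange then transmetalation).

Step 14
Reactants: 19 (2E,4Z,6R,7E)-4-ethyl-8-iodo-2,6-dimethylnona-2,4,7-trienal; 27 tributyl[(1E,3E,5E)-2-ethyl-6-phenylhexa-1,3,5-trien-1-yl]stannane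
Product: 29 (1R,3aR,4R,5S,7aS)-3,5-diethyl-1,4,7-trimethyl-5-[(1E,3E)-4-phenylbuta-1,3-dien-1-yl]-3a,4,5,7a-tetrahydro-1H-indene-4-carbaldehyde, via hexaenal 28 (not isolated)
Conditions: Pd2(dba)3 (cat.), AsPh3 (cat.), CuI (cat.), degassed DMF, rt, dark; then 60–80 °C in the same flask
Reagents that add atoms: none
Why: Oxidative addition of zerovalent palladium into the C–I bond of 19, tin-to-palladium transmetalation of 27 and reductive elimination join C8 to C9 (numbering of 28; C7–C6 of the indene) with retention of both alkene geometries, which creates the (7E,9E)-diene of 28 three atoms away from the enal; the closest known type is a tandem Stille coupling–intramolecular Diels–Alder reaction of a 1,3,8-nonatriene. The [4+2] cycloaddition that follows in the same flask is suprafacial on both components: the cyclohexene ring closes by the bonds C7–C3 (ring fusion C7a–C3a, the leading bond between the largest HOMO coefficient of the diene and the β-carbon of the enal) and C10–C2 (C5–C4), and the cyclopentene ring closes at the same time as the tether ring C3–C4=C5–C6–C7, whose Z double bond holds diene and dienophile together. C4 and C5 of the product (both quaternary) take their relative configuration from the E geometry of the enal and the 9E geometry of the diene, and the trans ring fusion C3a/C7a from the transition state with the formyl group endo and the tether exo. The absolute sense comes from the one existing stereocentre C6 of 28 (C1 of the product): its hydrogen eclipses the C7=C8 bond to avoid allylic 1,3-strain with the C8 methyl group, so the dienophile is delivered to the diene face anti to the C6 methyl group. The step needs chemoselective coupling at the alkenyl iodide without loss of geometry or reaction of the aldehyde, which the neutral base-free conditions at room temperature should secure, and endo as well as facial selectivity, which the formyl activation and the allylic stereocentre should secure.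

Step 15
Reactants: 29 (1R,3aR,4R,5S,7aS)-3,5-diethyl-1,4,7-trimethyl-5-[(1E,3E)-4-phenylbuta-1,3-dien-1-yl]-3a,4,5,7a-tetrahydro-1H-indene-4-carbaldehyde
Product: 30 (1R,3aR,4R,5S,7aS)-3,5-diethyl-1,4,7-trimethyl-5-[(1E,3E)-4-phenylbuta-1,3-dien-1-yl]-3a,4,5,7a-tetrahydro-1H-indene-4-carboxylic acid
Conditions: NaClO2, NaH2PO4, 2-methylbut-2-ene, t-BuOH/H2O, 0 °C to rt
Reagents that add atoms: sodium chlorite NaClO2 [Na+].[O-]Cl=O
Why: Pinnick (chlorite) oxidation converts the hindered α-quaternary aldehyde, which has no epimerisable position, into the acid, while 2-methylbut-2-ene scavenges hypochlorous acid so that the diene and ring alkenes should not be chlorinated.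

**Compound list**
1 | methyl (2R)-3-hydroxy-2-methylpropanoate | C[C@H](CO)C(=O)OC | starting material
2 | methyl (2R)-3-{[tert-butyl(dimethyl)silyl]oxy}-2-methylpropanoate | C[C@H](CO[Si](C)(C)C(C)(C)C)C(=O)OC | intermediate
3 | (2R)-3-{[tert-butyl(dimethyl)silyl]oxy}-2-methylpropanal | C[C@H](CO[Si](C)(C)C(C)(C)C)C=O | intermediate
4 | tert-butyl(dimethyl){[(2S)-2-methylbut-3-yn-1-yl]oxy}silane | C[C@H](CO[Si](C)(C)C(C)(C)C)C#C | intermediate
5 | {(3S)-4-{[tert-butyl(dimethyl)silyl]oxy}-3-methylbut-1-yn-1-yl}lithium (lithium acetylide of 4) | C[C@H](CO[Si](C)(C)C(C)(C)C)C#C[Li] | intermediate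
6 | tert-butyl(dimethyl){[(2S)-2-methylpent-3-yn-1-yl]oxy}silane | C[C@H](CO[Si](C)(C)C(C)(C)C)C#CC | intermediate
7 | chlorobis(cyclopentadienyl){(2E,4S)-5-{[tert-butyl(dimethyl)silyl]oxy}-4-methylpent-2-en-2-yl}zirconium, Cp2Zr(Cl)(alkenyl), Cp rings drawn σ-bonded | C[C@H](CO[Si](C)(C)C(C)(C)C)/C=C(\C)[Zr](Cl)(C1C=CC=C1)C1C=CC=C1 | intermediate
8 | tert-butyl{[(2S,3E)-4-iodo-2-methylpent-3-en-1-yl]oxy}dimethylsilane | C[C@H](CO[Si](C)(C)C(C)(C)C)/C=C(\C)I | intermediate
9 | (2S,3E)-4-iodo-2-methylpent-3-en-1-ol | C[C@H](CO)/C=C(\C)I | intermediate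
10 | (2S,3E)-4-iodo-2-methylpent-3-enal | C[C@H](C=O)/C=C(\C)I | intermediate
11 | methyl [bis(2,2,2-trifluoroethoxy)phosphoryl]acetate | COC(=O)CP(=O)(OCC(F)(F)F)OCC(F)(F)F | starting material
12 | potassium enolate of 11 | COC(=O)[CH-]P(=O)(OCC(F)(F)F)OCC(F)(F)F.[K+] | intermediate
13 | methyl 2-[bis(2,2,2-trifluoroethoxy)phosphoryl]butanoate (racemic) | CCC(C(=O)OC)P(=O)(OCC(F)(F)F)OCC(F)(F)F | intermediate
14 | potassium salt of 13 (phosphonate carbanion) | CC[C-](C(=O)OC)P(=O)(OCC(F)(F)F)OCC(F)(F)F.[K+] | intermediate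
15 | methyl (2Z,4R,5E)-2-ethyl-6-iodo-4-methylhepta-2,5-dienoate | C[C@H](/C=C(/CC)C(=O)OC)/C=C(\C)I | intermediate
16 | (2Z,4R,5E)-2-ethyl-6-iodo-4-methylhepta-2,5-dien-1-ol | C[C@H](/C=C(/CC)CO)/C=C(\C)I | intermediate
17 | 2-(triphenylphosphoranylidene)propanal | CC(C=O)=P(c1ccccc1)(c1ccccc1)c1ccccc1 | starting material
18 | (2Z,4R,5E)-2-ethyl-6-iodo-4-methylhepta-2,5-dienal | C[C@H](/C=C(/CC)C=O)/C=C(\C)I | intermediate
19 | (2E,4Z,6R,7E)-4-ethyl-8-iodo-2,6-dimethylnona-2,4,7-trienal | C[C@H](/C=C(/CC)\C=C(/C)C=O)/C=C(\C)I | intermediate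
20 | 2-ethylprop-2-enal (2-ethylacrolein) | CCC(=C)C=O | starting material
21 | 2,3-dibromo-2-ethylpropanal (racemic) | CCC(Br)(CBr)C=O | intermediate
22 | (2E)-3-bromo-2-ethylprop-2-enal | O=C/C(CC)=C/Br | intermediate
23 | diethyl [(2E)-3-phenylprop-2-en-1-yl]phosphonate | CCOP(=O)(OCC)C/C=C/c1ccccc1 | starting material
24 | lithium salt of 23 (α-lithiated cinnamylphosphonate) | CCOP(=O)(OCC)[CH-]/C=C/c1ccccc1.[Li+] | intermediate
25 | [(1E,3E,5E)-6-bromo-5-ethylhexa-1,3,5-trien-1-yl]benzene | Br/C=C(\CC)/C=C/C=C/c1ccccc1 | intermediate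
26 | [(1E,3E,5E)-2-ethyl-6-phenylhexa-1,3,5-trien-1-yl]lithium | [Li]/C=C(\CC)/C=C/C=C/c1ccccc1 | intermediate
27 | tributyl[(1E,3E,5E)-2-ethyl-6-phenylhexa-1,3,5-trien-1-yl]stannane | CCCC[Sn](CCCC)(CCCC)/C=C(\CC)/C=C/C=C/c1ccccc1 | intermediate
28 | (2E,4Z,6S,7E,9E,11E,13E)-4,10-diethyl-2,6,8-trimethyl-14-phenyltetradeca-2,4,7,9,11,13-hexaenal | C[C@H](/C=C(/CC)\C=C(/C)C=O)/C=C(\C)/C=C(\CC)/C=C/C=C/c1ccccc1 | intermediate
29 | (1R,3aR,4R,5S,7aS)-3,5-diethyl-1,4,7-trimethyl-5-[(1E,3E)-4-phenylbuta-1,3-dien-1-yl]-3a,4,5,7a-tetrahydro-1H-indene-4-carbaldehyde | CCC1=C[C@@H](C)[C@@H]2C(C)=C[C@@](/C=C/C=C/c3ccccc3)(CC)[C@](C)(C=O)[C@@H]12 | intermediate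
30 | (1R,3aR,4R,5S,7aS)-3,5-diethyl-1,4,7-trimethyl-5-[(1E,3E)-4-phenylbuta-1,3-dien-1-yl]-3a,4,5,7a-tetrahydro-1H-indene-4-carboxylic acid | CCC1=C[C@@H](C)[C@@H]2C(C)=C[C@@](/C=C/C=C/c3ccccc3)(CC)[C@](C)(C(=O)O)[C@@H]12 | target

Total step count: 15. Longest linear sequence: 11 steps (steps 1–6, 8, 9, 10, 14, 15).

**Steps most likely to fail**

Step 14. Transmetalation between two trisubstituted alkenyl partners may be slow, so that protodestannylation or homocoupling competes. The Z-configured dienal part of 28 may isomerise or undergo a 1,5-hydrogen shift on warming before it cyclises. Endo selectivity may erode at the temperature the cycloaddition needs. The fallback moves the coupling one stage earlier and lets a Wittig reaction trigger the cycloaddition. It sets out from 16 and 27, which are coupled under the same palladium conditions to (2Z,4S,5E,7E,9E,11E)-2,8-diethyl-4,6-dimethyl-12-phenyldodeca-2,5,7,9,11-pentaen-1-ol F1. This compound has no dienophile and can be purified. MnO2 oxidation gives (2Z,4S,5E,7E,9E,11E)-2,8-diethyl-4,6-dimethyl-12-phenyldodeca-2,5,7,9,11-pentaenal F2, and olefination with ylide 17 forms 28 in the absence of palladium and tin. Hexaenal 28 is then cyclised at low temperature with Me2AlCl bound to the formyl group instead of by heat, and the route is rejoined at 29.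

Step 8. The α-stereocentre of the β,γ-unsaturated aldehyde 10 may epimerise, or its double bond may move into conjugation, under the basic olefination conditions, and Z selectivity may be incomplete. The fallback reverses the polarity of the olefination so that no enolisable aldehyde is needed. It sets out from alcohol 9: iodination (I2, PPh3, imidazole) gives (2E,4S)-2,5-diiodo-4-methylpent-2-ene F3, and heating with PPh3 in MeCN gives [(2S,3E)-4-iodo-2-methylpent-3-en-1-yl]triphenylphosphonium iodide F4. Deprotonation with NaN(SiMe3)2 in THF at −78 °C gives the non-stabilised ylide [(2S,3E)-4-iodo-2-methylpent-3-en-1-ylidene]triphenylphosphorane F5. This reacts with 1-{[tert-butyl(dimethyl)silyl]oxy}butan-2-one F6 (from commercial 1-hydroxybutan-2-one, tert-butyl(chloro)dimethylsilane and imidazole) in a Z-selective Wittig reaction of an α-alkoxy ketone to give tert-butyl{[(2Z,4R,5E)-2-ethyl-6-iodo-4-methylhepta-2,5-dien-1-yl]oxy}dimethylsilane F7. Bu4NF frees alcohol 16, where the route is rejoined, and step 9 is no longer needed.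

Step 10. Enal 18 may isomerise from Z to E while it waits for the slowly reacting formyl ylide, and product 19 may be homologated a second time by 17. The fallback traps 18 with a more reactive ester ylide and adjusts the oxidation level afterwards. It sets out from 16: MnO2 and methyl 2-(triphenylphosphoranylidene)propanoate in CH2Cl2 at rt (tandem oxidation–Wittig) give methyl (2E,4Z,6R,7E)-4-ethyl-8-iodo-2,6-dimethylnona-2,4,7-trienoate F8, which cannot be homologated further. iBu2AlH at −78 °C gives (2E,4Z,6R,7E)-4-ethyl-8-iodo-2,6-dimethylnona-2,4,7-trien-1-ol F9, and MnO2 oxidation returns to 19.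

**Further compounds**
F1 | step 14 | (2Z,4S,5E,7E,9E,11E)-2,8-diethyl-4,6-dimethyl-12-phenyldodeca-2,5,7,9,11-pentaen-1-ol | C[C@H](/C=C(/CC)CO)/C=C(\C)/C=C(\CC)/C=C/C=C/c1ccccc1
F2 | step 14 | (2Z,4S,5E,7E,9E,11E)-2,8-diethyl-4,6-dimethyl-12-phenyldodeca-2,5,7,9,11-pentaenal | C[C@H](/C=C(/CC)C=O)/C=C(\C)/C=C(\CC)/C=C/C=C/c1ccccc1
F3 | step 8 | (2E,4S)-2,5-diiodo-4-methylpent-2-ene | C[C@H](CI)/C=C(\C)I
F4 | step 8 | [(2S,3E)-4-iodo-2-methylpent-3-en-1-yl]triphenylphosphonium iodide | C[C@H](C[P+](c1ccccc1)(c1ccccc1)c1ccccc1)/C=C(\C)I.[I-]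
F5 | step 8 | [(2S,3E)-4-iodo-2-methylpent-3-en-1-ylidene]triphenylphosphorane | C[C@H](C=P(c1ccccc1)(c1ccccc1)c1ccccc1)/C=C(\C)I
F6 | step 8 | 1-{[tert-butyl(dimethyl)silyl]oxy}butan-2-one | CCC(=O)CO[Si](C)(C)C(C)(C)C
F7 | step 8 | tert-butyl{[(2Z,4R,5E)-2-ethyl-6-iodo-4-methylhepta-2,5-dien-1-yl]oxy}dimethylsilane | C[C@H](/C=C(/CC)CO[Si](C)(C)C(C)(C)C)/C=C(\C)I
F8 | step 10 | methyl (2E,4Z,6R,7E)-4-ethyl-8-iodo-2,6-dimethylnona-2,4,7-trienoate | C[C@H](/C=C(/CC)\C=C(/C)C(=O)OC)/C=C(\C)I
F9 | step 10 | (2E,4Z,6R,7E)-4-ethyl-8-iodo-2,6-dimethylnona-2,4,7-trien-1-ol | C[C@H](/C=C(/CC)\C=C(/C)CO)/C=C(\C)I
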